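Everything rests on cutting the aryl ether bond O1–C8a of ring C. O1 joins the single stereocentre C2 directly to the aromatic carbon C8a of ring A, so an (S)-configured benzylic alcohol, set beforehand by oxazaborolidine reduction, can be coupled with an ortho-bromoarene under palladium catalysis without any bond to C2 being broken. One operation thus closes the pyran ring and delivers the 2S ether with retention. The cyclisation substrate is an open chain: a free (S)-carbinol beside the trimethoxyphenyl ring, the C4 oxygen masked as a silyl ether (both epimers, oxidised to the ketone at the end), and bromine on the future C8a.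

Key step: step 4

Remark: 2-bromo-4,6-dimethoxybenzaldehyde is treated as a catalogue compound, and the silyloxy carbon (C4 of the chroman) is carried as both epimers because it becomes the carbonyl carbon in the last step; names mark it RS and SMILES strings leave it unassigned.

Step 1
Reactants: 1 1-(3,4,5-trimethoxyphenyl)ethanone; 2 2-bromo-4,6-dimethoxybenzaldehyde
Product: 4 rac-3-(2-bromo-4,6-dimethoxyphenyl)-3-hydroxy-1-(3,4,5-trimethoxyphenyl)propan-1-one, via lithium enolate 3 (not isolated)
Conditions: LiN(i-Pr)2 (1.05 equiv), THF, −78 °C, then 2, −78 °C; AcOH in THF at −78 °C; Et3N-deactivated silica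
Reagents that add atoms: none
Why: Directed aldol addition in which the preformed lithium enolate of the methyl ketone adds to the non-enolisable aldehyde at low temperature and a cold quench forestalls retro-aldol cleavage and dehydration, the new carbinol centre forming as a racemate, which is acceptable because this carbon ends as the C4 carbonyl.

Step 2
Reactants: 4 rac-3-(2-bromo-4,6-dimethoxyphenyl)-3-hydroxy-1-(3,4,5-trimethoxyphenyl)propan-1-one
Product: 5 rac-3-(2-bromo-4,6-dimethoxyphenyl)-3-[(tert-butyldimethylsilyl)oxy]-1-(3,4,5-trimethoxyphenyl)propan-1-one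
Conditions: TBSOTf, 2,6-lutidine, CH2Cl2, −78 → 0 °C
Reagents that add atoms: tert-butyldimethylsilyl trifluoromethanesulfonate (TBSOTf), CC(C)(C)[Si](C)(C)OS(=O)(=O)C(F)(F)F
Why: O-Silylation of a hindered secondary benzylic alcohol with a silyl triflate and a hindered pyridine base is fast at low temperature, so the β-hydroxy ketone should be capped before it can fragment or eliminate, and no stereocentre is touched.

Step 3
Reactants: 5 rac-3-(2-bromo-4,6-dimethoxyphenyl)-3-[(tert-butyldimethylsilyl)oxy]-1-(3,4,5-trimethoxyphenyl)propan-1-one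
Product: 6 (1S,3RS)-3-(2-bromo-4,6-dimethoxyphenyl)-3-[(tert-butyldimethylsilyl)oxy]-1-(3,4,5-trimethoxyphenyl)propan-1-ol
Conditions: (R)-1-methyl-3,3-diphenyltetrahydro-1H,3H-pyrrolo[1,2-c][1,3,2]oxazaborole (20 mol%), BH3·SMe2, THF, −20 °C, slow addition of 5; MeOH quench
Reagents that add atoms: none
Why: Corey–Bakshi–Shibata reduction in which the (R)-oxazaborolidine binds borane and the aryl ketone with the aryl group as the large substituent and delivers hydride to one carbonyl face, which should set the S carbinol under catalyst control in both enantiomers of 5 (the (S)-catalyst gives R alcohols from aryl alkyl ketones), leaving two C3 epimers that converge later.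

Step 4
Reactants: 6 (1S,3RS)-3-(2-bromo-4,6-dimethoxyphenyl)-3-[(tert-butyldimethylsilyl)oxy]-1-(3,4,5-trimethoxyphenyl)propan-1-ol
Product: 7 (2S,4RS)-4-[(tert-butyldimethylsilyl)oxy]-5,7-dimethoxy-2-(3,4,5-trimethoxyphenyl)chromane
Conditions: Pd(OAc)2 (5 mol%), 2-(di-tert-butylphosphino)-1,1'-binaphthyl (6 mol%), Cs2CO3, toluene, 70 °C, argon
Reagents that add atoms: none
Why: Zerovalent palladium, generated in the flask from Pd(OAc)2 and the phosphine, inserts into the C8a–Br bond, Cs2CO3 removes the proton of the palladium-bound C2 hydroxyl to give a seven-membered aryl alkoxide chelate of divalent palladium (Pd, C8a, C4a, C4, C3, C2, O), and C–O reductive elimination forms O1–C8a. The closest known reaction type is the intramolecular Buchwald–Hartwig etherification of aryl bromides with tethered secondary alcohols, an established entry to chromans. Ring C closes as a six-membered ring by ipso substitution at C8a, exo with respect to the C8a–Br bond that is broken, and the ortho relation between bromine and the side chain makes C8a the only carbon the oxygen can reach. No stereocentre is formed: C2 keeps the S configuration from step 3 with retention because only its O–H bond reacts, and both C4 epimers should cyclise. The selectivity needed is reductive elimination over β-hydride elimination of the benzylic alkoxide, which the bulky, electron-rich di-tert-butyl biaryl phosphine secures, together with silence of the C4 oxygen, which the silyl ether secures by excluding a second alkoxide, retro-aldol cleavage and chalcone formation under base. Both methoxy groups are meta to bromine, so they do not retard oxidative addition by resonance.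

Step 5
Reactants: 7 (2S,4RS)-4-[(tert-butyldimethylsilyl)oxy]-5,7-dimethoxy-2-(3,4,5-trimethoxyphenyl)chromane
Product: 8 (2S,4RS)-5,7-dimethoxy-2-(3,4,5-trimethoxyphenyl)chroman-4-ol
Conditions: Bu4NF (1 M in THF), THF, 0 °C → rt; aqueous NaHCO3 work-up, crude material carried on
Reagents that add atoms: none
Why: Fluoride-induced cleavage of the Si–O bond (silyl ether deprotection) runs without acid, so the ionisation-prone, electron-rich benzylic C4–O bond and the C2 ether should survive and no stereocentre is affected.

Step 6
Reactants: 8 (2S,4RS)-5,7-dimethoxy-2-(3,4,5-trimethoxyphenyl)chroman-4-ol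
Product: 9 (2S)-5,7-dimethoxy-2-(3,4,5-trimethoxyphenyl)chroman-4-one (CNP0348225.1)
Conditions: Dess–Martin periodinane, NaHCO3, CH2Cl2, 0 °C → rt
Reagents that add atoms: none
Why: Dess–Martin oxidation of the secondary benzylic alcohol under NaHCO3 buffering should turn both C4 epimers into the one ketone without acid or strong base, so C2, which could epimerise by base-induced ring opening to the chalcone, stays S.

Compound list
1 | 1-(3,4,5-trimethoxyphenyl)ethanone | CC(=O)c1cc(OC)c(OC)c(OC)c1 | starting material
2 | 2-bromo-4,6-dimethoxybenzaldehyde | COc1cc(Br)c(C=O)c(OC)c1 | starting material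
3 | lithium 1-(3,4,5-trimethoxyphenyl)ethenolate (lithium enolate of 1) | [Li+].[O-]C(=C)c1cc(OC)c(OC)c(OC)c1 | intermediate
4 | rac-3-(2-bromo-4,6-dimethoxyphenyl)-3-hydroxy-1-(3,4,5-trimethoxyphenyl)propan-1-one | OC(CC(=O)c1cc(OC)c(OC)c(OC)c1)c1c(Br)cc(OC)cc1OC | intermediate
5 | rac-3-(2-bromo-4,6-dimethoxyphenyl)-3-[(tert-butyldimethylsilyl)oxy]-1-(3,4,5-trimethoxyphenyl)propan-1-one | CC(C)(C)[Si](C)(C)OC(CC(=O)c1cc(OC)c(OC)c(OC)c1)c1c(Br)cc(OC)cc1OC | intermediate
6 | (1S,3RS)-3-(2-bromo-4,6-dimethoxyphenyl)-3-[(tert-butyldimethylsilyl)oxy]-1-(3,4,5-trimethoxyphenyl)propan-1-ol (S at the carbinol, both epimers at the silyloxy carbon) | O[C@H](c1cc(OC)c(OC)c(OC)c1)CC(O[Si](C)(C)C(C)(C)C)c1c(Br)cc(OC)cc1OC | intermediate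
7 | (2S,4RS)-4-[(tert-butyldimethylsilyl)oxy]-5,7-dimethoxy-2-(3,4,5-trimethoxyphenyl)chromane (S at C2, both epimers at C4) | COc1cc(OC)c2c(c1)O[C@H](c1cc(OC)c(OC)c(OC)c1)CC2O[Si](C)(C)C(C)(C)C | intermediate
8 | (2S,4RS)-5,7-dimethoxy-2-(3,4,5-trimethoxyphenyl)chroman-4-ol (S at C2, both epimers at C4) | COc1cc(OC)c2c(c1)O[C@H](c1cc(OC)c(OC)c(OC)c1)CC2O | intermediate
9 | (2S)-5,7-dimethoxy-2-(3,4,5-trimethoxyphenyl)chroman-4-one | COc1cc(OC)c2c(c1)O[C@H](c1cc(OC)c(OC)c(OC)c1)CC2=O | target

Total step count: 6
Longest linear sequence: 6 steps (from 1 or 2 to 9)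

Steps most likely to fail

Step 4. The palladium alkoxide may undergo β-hydride elimination (ketone formation with loss of bromine) instead of C–O reductive elimination, oxidative addition next to the branched silyloxy carbon may stall, or the silyl group may migrate from the C4 oxygen to the C2 oxygen under carbonate. The fallback forms the other ether bond of ring C, C2–O1, by substitution with inversion, and sets out from 5. Reduction of 5 with the enantiomeric (S)-1-methyl-3,3-diphenyltetrahydro-1H,3H-pyrrolo[1,2-c][1,3,2]oxazaborole and BH3·SMe2 should give (1R,3RS)-3-(2-bromo-4,6-dimethoxyphenyl)-3-[(tert-butyldimethylsilyl)oxy]-1-(3,4,5-trimethoxyphenyl)propan-1-ol F1. Miyaura borylation (bis(pinacolato)diboron, PdCl2[1,1'-bis(diphenylphosphino)ferrocene], KOAc, dioxane, 80 °C) should convert the bromide into the arylboronic ester (1R,3RS)-3-[(tert-butyldimethylsilyl)oxy]-3-[2,4-dimethoxy-6-(4,4,5,5-tetramethyl-1,3,2-dioxaborolan-2-yl)phenyl]-1-(3,4,5-trimethoxyphenyl)propan-1-ol F2. Oxidation with NaBO3·4H2O in THF/water should give the phenol 2-[(1RS,3R)-1-[(tert-butyldimethylsilyl)oxy]-3-hydroxy-3-(3,4,5-trimethoxyphenyl)propyl]-3,5-dimethoxyphenol F3. A Mitsunobu reaction (PPh3, diisopropyl azodicarboxylate, THF, 0 °C) should then close ring C by attack of the phenol oxygen on the activated carbinol carbon with inversion, R to S, and the sequence comes back to the route at 7.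

Step 3. Facial selectivity may be insufficient for the enantiomer of 5 that is mismatched with the oxazaborolidine, and uncatalysed borane reduction or borane complexation by the many ether oxygens may erode the preference for the S carbinol. The fallback sets out from 5 and comes back at 6, replacing borane chemistry by Noyori–Ikariya asymmetric transfer hydrogenation with RuCl(p-cymene)[(S,S)-N-(p-toluenesulfonyl)-1,2-diphenylethylenediamine] and HCO2H/Et3N in CH2Cl2 at room temperature. Hydride and proton are transferred from a chiral ruthenium hydride amine complex through an outer-sphere six-membered transition state that recognises the aryl ring, with no Lewis acid and no background reductant. The (S,S)-catalyst gives S alcohols from aryl alkyl ketones. No new compound arises on this way (F0).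

Step 1. The addition may revert (retro-aldol) on warming, and the aldol may lose water to the chalcone, both favoured by the electron-rich, doubly ortho-substituted aldehyde and by the acidity of the aryl ketone α-protons. The fallback builds the ketone only after silylation and sets out from 2. N-Methoxy-N-methylacetamide is deprotonated with LiN(i-Pr)2 in THF at −78 °C to the lithium enolate of N-methoxy-N-methylacetamide F4, an amide enolate whose addition to 2 is much less reversible. The adduct rac-3-(2-bromo-4,6-dimethoxyphenyl)-3-hydroxy-N-methoxy-N-methylpropanamide F5 is silylated (TBSOTf, 2,6-lutidine, CH2Cl2, −78 °C) to rac-3-(2-bromo-4,6-dimethoxyphenyl)-3-[(tert-butyldimethylsilyl)oxy]-N-methoxy-N-methylpropanamide F6. Weinreb ketone synthesis with commercial 3,4,5-trimethoxyphenylmagnesium bromide (THF, 0 °C) should then give the ketone, so the sequence comes back to the route at 5 and replaces 1 as the source of the trimethoxyphenyl ring.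

Further compounds
F1 | step 4 | (1R,3RS)-3-(2-bromo-4,6-dimethoxyphenyl)-3-[(tert-butyldimethylsilyl)oxy]-1-(3,4,5-trimethoxyphenyl)propan-1-ol | O[C@@H](c1cc(OC)c(OC)c(OC)c1)CC(O[Si](C)(C)C(C)(C)C)c1c(Br)cc(OC)cc1OC
F2 | step 4 | (1R,3RS)-3-[(tert-butyldimethylsilyl)oxy]-3-[2,4-dimethoxy-6-(4,4,5,5-tetramethyl-1,3,2-dioxaborolan-2-yl)phenyl]-1-(3,4,5-trimethoxyphenyl)propan-1-ol | O[C@@H](c1cc(OC)c(OC)c(OC)c1)CC(O[Si](C)(C)C(C)(C)C)c1c(B2OC(C)(C)C(C)(C)O2)cc(OC)cc1OC
F3 | step 4 | 2-[(1RS,3R)-1-[(tert-butyldimethylsilyl)oxy]-3-hydroxy-3-(3,4,5-trimethoxyphenyl)propyl]-3,5-dimethoxyphenol | O[C@@H](c1cc(OC)c(OC)c(OC)c1)CC(O[Si](C)(C)C(C)(C)C)c1c(O)cc(OC)cc1OC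
F0 | step 3 | none | none
F4 | step 1 | lithium enolate of N-methoxy-N-methylacetamide | [Li+].[O-]C(=C)N(C)OC
F5 | step 1 | rac-3-(2-bromo-4,6-dimethoxyphenyl)-3-hydroxy-N-methoxy-N-methylpropanamide | CON(C)C(=O)CC(O)c1c(Br)cc(OC)cc1OC
F6 | step 1 | rac-3-(2-bromo-4,6-dimethoxyphenyl)-3-[(tert-butyldimethylsilyl)oxy]-N-methoxy-N-methylpropanamide | CON(C)C(=O)CC(O[Si](C)(C)C(C)(C)C)c1c(Br)cc(OC)cc1OC
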